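**Strategy.** The cyclohexane ring is cut at C1–C2 and C5–C6 (quinic acid numbering: C1 = quaternary carbinol, C5 = caffeoyloxy carbon). Both are aldol bonds: O5 is β to the C1 carbonyl of a pyruvate, and O1 is β to a ketone at C3 (the later free 3-OH). In one operation a pyruvate enol silane (C6–C1) and a four-carbon α-alkoxy aldehyde carrying its methyl ketone masked as an enol silane (C5–C2) are joined by two Mukaiyama aldol additions, chelation-controlled at C5 and chair-controlled at C1. The product is a protected 3-dehydroquinate whose C3 ketone distinguishes O3 from O5.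

Key step: step 7

Remark: the target is the (3R,5R) series of (−)-quinic acid, with 1-OH, 3-OH and 4-O on one ring face and 5-O and CO2H on the other; (R)-but-3-ene-1,2-diol and tert-butyl pyruvate are taken as commercial.

**Step 1**
Reactants: 1 (2R)-but-3-ene-1,2-diol
Product: 2 (4R)-4-ethenyl-2-(4-methoxyphenyl)-1,3-dioxolane (both acetal epimers)
Conditions: 4-MeOC6H4CH(OMe)2, PPTS (cat.), CH2Cl2, rt
Reagents that add atoms: 4-methoxybenzaldehyde dimethyl acetal, COC(OC)c1ccc(OC)cc1
Why: Acid-catalysed transacetalisation of the 1,2-diol gives the five-membered p-methoxybenzylidene acetal; the carbinol stereocentre is untouched and the new acetal carbon is removed in step 4.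

**Step 2**
Reactants: 2 (4R)-4-ethenyl-2-(4-methoxyphenyl)-1,3-dioxolane
Product: 3 1-[(4S)-2-(4-methoxyphenyl)-1,3-dioxolan-4-yl]ethan-1-one
Conditions: PdCl2 (10 mol%), Cu(OAc)2 (20 mol%), O2 (1 atm), DMA/H2O, rt
Reagents that add atoms: water, O
Why: Wacker oxidation should give the Markovnikov methyl ketone, the usual outcome for vinyl-1,3-dioxolanes, and the acetate-buffered copper co-oxidant keeps the medium free of HCl so that acetal and α-stereocentre survive.

**Step 3**
Reactants: 3 1-[(4S)-2-(4-methoxyphenyl)-1,3-dioxolan-4-yl]ethan-1-one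
Product: 4 tert-butyl({1-[(4S)-2-(4-methoxyphenyl)-1,3-dioxolan-4-yl]ethenyl}oxy)dimethylsilane
Conditions: LiN(i-Pr)2, THF, −78 °C; then t-BuMe2SiCl, DMPU, −78 → 0 °C
Reagents that add atoms: tert-butyldimethylsilyl chloride, CC(C)(C)[Si](C)(C)Cl
Why: Kinetic deprotonation by the hindered amide occurs at the methyl group, not at the ring C–H, and O-silylation of the lithium enolate gives the less substituted silyl enol ether without touching the stereocentre.

**Step 4**
Reactants: 4 tert-butyl({1-[(4S)-2-(4-methoxyphenyl)-1,3-dioxolan-4-yl]ethenyl}oxy)dimethylsilane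
Product: 5 (2S)-3-[(tert-butyldimethylsilyl)oxy]-2-[(4-methoxyphenyl)methoxy]but-3-en-1-ol
Conditions: i-Bu2AlH, CH2Cl2, −78 → 0 °C; aq. Rochelle salt
Reagents that add atoms: none
Why: Reductive opening of the p-methoxybenzylidene acetal: aluminium binds the less hindered primary oxygen and hydride cleaves that C–O bond, so the PMB group stays on the secondary oxygen; the silyl enol ether is not reduced.

**Step 5**
Reactants: 5 (2S)-3-[(tert-butyldimethylsilyl)oxy]-2-[(4-methoxyphenyl)methoxy]but-3-en-1-ol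
Product: 6 (2R)-3-[(tert-butyldimethylsilyl)oxy]-2-[(4-methoxyphenyl)methoxy]but-3-enal
Conditions: Dess–Martin periodinane, NaHCO3, CH2Cl2, 0 °C; used crude at once
Reagents that add atoms: none
Why: Dess–Martin oxidation under buffered, base-free conditions should give the α-alkoxy aldehyde without enolisation of C2 or migration of the enol double bond.

**Step 6**
Reactants: 7 tert-butyl 2-oxopropanoate (tert-butyl pyruvate)
Product: 8 tert-butyl 2-[(trimethylsilyl)oxy]prop-2-enoate
Conditions: Me3SiCl, Et3N, DMF, rt; distillation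
Reagents that add atoms: chlorotrimethylsilane, C[Si](C)(C)Cl
Why: Soft enolisation and O-silylation of the α-keto ester gives the 2-silyloxyacrylate, a known pyruvate enolate equivalent.

**Step 7**
Reactants: 6 (2R)-3-[(tert-butyldimethylsilyl)oxy]-2-[(4-methoxyphenyl)methoxy]but-3-enal; 8 tert-butyl 2-[(trimethylsilyl)oxy]prop-2-enoate
Product: 11 tert-butyl (1R,4S,5R)-1,5-dihydroxy-4-[(4-methoxyphenyl)methoxy]-3-oxocyclohexane-1-carboxylate, via open-chain aldol silyl ether 9 (not isolated), via cyclised 5-O-trimethylsilyl ether 10 (not isolated)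
Conditions: MgBr2·OEt2 (3 equiv), 8 (3 equiv), CH2Cl2, −78 → −20 °C, slow addition of 6; then aq. citric acid, THF, 0 °C
Reagents that add atoms: none
Why: MgBr2 chelates the aldehyde oxygen and the C4 ether oxygen of 6; the CH2 carbon of 8 (C6) adds to C5 anti to the enol silane substituent of the chelate, and the α-keto ester so released at C1, held as its own magnesium chelate, is attacked by the terminal carbon (C2) of the tert-butyldimethylsilyl enol ether, after which both silyl groups are lost on work-up. The closest known reaction types are the Lewis acid promoted aldol addition of 2-silyloxyacrylates to α-alkoxy aldehydes, the Mukaiyama aldol addition of enol silanes to chelated pyruvates, and tandem Mukaiyama aldol annulations of silyl enol ethers with two-point electrophiles. The carbocycle closes in the 6-(enolendo)-exo-trig aldol mode. C5 is controlled by the Cram chelate of the C4 stereocentre (4,5-syn, which becomes trans-diequatorial), and C1 by a chair transition state that keeps OPMB, O5 and the bulky tert-butyl ester equatorial and places the forming C1–O bond axial, the preference also shown by the uncatalysed cyclisation of the biosynthetic diketo acid. The step needs 8, not the more nucleophilic enol silane of a second molecule of 6, to take the aldehyde: 6 is added slowly to an excess of 8 so that it stays dilute, and within one molecule its enol silane could only close a four-membered ring onto C5. The acidic C4–H is safe from epimerisation because the ketone is carried as the enol silane and no base is present, and the tert-butyl ester slows lactonisation of the aldolate.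

**Step 8**
Reactants: 11 tert-butyl (1R,4S,5R)-1,5-dihydroxy-4-[(4-methoxyphenyl)methoxy]-3-oxocyclohexane-1-carboxylate
Product: 12 tert-butyl (1S,3R,4S,5R)-1,3,5-trihydroxy-4-[(4-methoxyphenyl)methoxy]cyclohexane-1-carboxylate (tert-butyl 4-O-PMB-quinate)
Conditions: LiBH(s-Bu)3, THF, −78 °C; aq. NH4Cl
Reagents that add atoms: none
Why: The bulky borohydride should attack the cyclohexanone from the equatorial direction (axial attack is blocked by the axial 1-OH and disfavoured next to the equatorial 4-OPMB group), giving the axial 3-OH cis to O4 and O1; the ester is not reduced at −78 °C.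

**Step 9**
Reactants: 13 (2E)-3-(3,4-dihydroxyphenyl)prop-2-enoic acid (caffeic acid)
Product: 14 (2E)-3-{3,4-bis[(tert-butoxycarbonyl)oxy]phenyl}prop-2-enoic acid
Conditions: Boc2O, 1 M aq. NaOH, 1,4-dioxane, 0 °C; then aq. citric acid to pH 3
Reagents that add atoms: di-tert-butyl dicarbonate, CC(C)(C)OC(=O)OC(=O)OC(C)(C)C
Why: Schotten–Baumann acylation of the two phenoxides; any mixed anhydride formed at the carboxylate is hydrolysed back in the aqueous base.

**Step 10**
Reactants: 12 tert-butyl (1S,3R,4S,5R)-1,3,5-trihydroxy-4-[(4-methoxyphenyl)methoxy]cyclohexane-1-carboxylate; 14 (2E)-3-{3,4-bis[(tert-butoxycarbonyl)oxy]phenyl}prop-2-enoic acid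
Product: 17 tert-butyl (1S,3R,4R,5R)-5-{[(2E)-3-{3,4-bis[(tert-butoxycarbonyl)oxy]phenyl}prop-2-enoyl]oxy}-1,3-dihydroxy-4-[(4-methoxyphenyl)methoxy]cyclohexane-1-carboxylate, via O1/O3 phenylboronate 15 (not isolated), via 5-O-acylated phenylboronate 16 (not isolated)
Conditions: PhB(OH)2, 4 Å MS, CH2Cl2, rt; then 14, EDC·HCl, DMAP (cat.), 0 °C → rt; then pinacol, rt
Reagents that add atoms: phenylboronic acid, OB(O)c1ccccc1 (boron and phenyl are present in 15 and 16 only)
Why: Phenylboronic acid ties up the cis-1,3-diaxial diol O1/O3 as a six-membered boronate (transient protection), so the Steglich esterification can only occur at the equatorial 5-OH; transesterification with pinacol then frees O1 and O3.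

**Step 11**
Reactants: 17 tert-butyl (1S,3R,4R,5R)-5-{[(2E)-3-{3,4-bis[(tert-butoxycarbonyl)oxy]phenyl}prop-2-enoyl]oxy}-1,3-dihydroxy-4-[(4-methoxyphenyl)methoxy]cyclohexane-1-carboxylate
Product: 18 tert-butyl (1R,3R,4S,5R)-5-{[(2E)-3-{3,4-bis[(tert-butoxycarbonyl)oxy]phenyl}prop-2-enoyl]oxy}-1-hydroxy-4-[(4-methoxyphenyl)methoxy]-3-[(triethylsilyl)oxy]cyclohexane-1-carboxylate
Conditions: Et3SiCl, imidazole, CH2Cl2/DMF, 0 °C → rt
Reagents that add atoms: chlorotriethylsilane, CC[Si](Cl)(CC)CC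
Why: Silylation of the only secondary hydroxyl (axial 3-OH); the tertiary α-hydroxy ester OH is too hindered to react under these conditions.

**Step 12**
Reactants: 18 tert-butyl (1R,3R,4S,5R)-5-{[(2E)-3-{3,4-bis[(tert-butoxycarbonyl)oxy]phenyl}prop-2-enoyl]oxy}-1-hydroxy-4-[(4-methoxyphenyl)methoxy]-3-[(triethylsilyl)oxy]cyclohexane-1-carboxylate
Product: 19 tert-butyl (1R,3R,4S,5R)-5-{[(2E)-3-{3,4-bis[(tert-butoxycarbonyl)oxy]phenyl}prop-2-enoyl]oxy}-1,4-dihydroxy-3-[(triethylsilyl)oxy]cyclohexane-1-carboxylate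
Conditions: DDQ, CH2Cl2/pH 7 buffer, 0 °C
Reagents that add atoms: none
Why: Oxidative cleavage of the electron-rich PMB ether by DDQ under neutral conditions; silyl ether, esters, carbonates and the electron-poor cinnamate arene are inert.

**Step 13**
Reactants: 19 tert-butyl (1R,3R,4S,5R)-5-{[(2E)-3-{3,4-bis[(tert-butoxycarbonyl)oxy]phenyl}prop-2-enoyl]oxy}-1,4-dihydroxy-3-[(triethylsilyl)oxy]cyclohexane-1-carboxylate
Product: 20 tert-butyl (1R,3R,4S,5R)-5-{[(2E)-3-{3,4-bis[(tert-butoxycarbonyl)oxy]phenyl}prop-2-enoyl]oxy}-4-{[3-(tert-butoxy)-3-oxopropanoyl]oxy}-1-hydroxy-3-[(triethylsilyl)oxy]cyclohexane-1-carboxylate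
Conditions: HO2CCH2CO2t-Bu, EDC·HCl, DMAP (cat.), CH2Cl2, 0 °C
Reagents that add atoms: 3-(tert-butoxy)-3-oxopropanoic acid, CC(C)(C)OC(=O)CC(=O)O
Why: Steglich esterification of the free equatorial 4-OH with the malonic half ester at low temperature; O3 is blocked by the silyl ether and the tertiary 1-OH does not compete.

**Step 14**
Reactants: 20 tert-butyl (1R,3R,4S,5R)-5-{[(2E)-3-{3,4-bis[(tert-butoxycarbonyl)oxy]phenyl}prop-2-enoyl]oxy}-4-{[3-(tert-butoxy)-3-oxopropanoyl]oxy}-1-hydroxy-3-[(triethylsilyl)oxy]cyclohexane-1-carboxylate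
Product: 21 (1S,3R,4R,5R)-4-[(carboxyacetyl)oxy]-5-{[(2E)-3-(3,4-dihydroxyphenyl)prop-2-enoyl]oxy}-1,3-dihydroxycyclohexane-1-carboxylic acid (5-O-caffeoyl-4-O-malonylquinic acid)
Conditions: TFA/CH2Cl2/H2O, anisole, 0 °C → rt; reversed-phase chromatography
Reagents that add atoms: none
Why: Acidolysis removes all protecting groups in one operation (two tert-butyl esters and two aryl tert-butyl carbonates lose isobutene, the carbonates also CO2, and the silyl ether is hydrolysed), while the caffeoyl and malonyl esters are stable to acid and base-promoted acyl migration is avoided.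

**Compound list**
1 | (2R)-but-3-ene-1,2-diol | OC[C@H](O)C=C | starting material
2 | (4R)-4-ethenyl-2-(4-methoxyphenyl)-1,3-dioxolane | C=C[C@@H]1COC(c2ccc(OC)cc2)O1 | intermediate
3 | 1-[(4S)-2-(4-methoxyphenyl)-1,3-dioxolan-4-yl]ethan-1-one | CC(=O)[C@@H]1COC(c2ccc(OC)cc2)O1 | intermediate
4 | tert-butyl({1-[(4S)-2-(4-methoxyphenyl)-1,3-dioxolan-4-yl]ethenyl}oxy)dimethylsilane | C=C(O[Si](C)(C)C(C)(C)C)[C@@H]1COC(c2ccc(OC)cc2)O1 | intermediate
5 | (2S)-3-[(tert-butyldimethylsilyl)oxy]-2-[(4-methoxyphenyl)methoxy]but-3-en-1-ol | OC[C@H](OCc1ccc(OC)cc1)C(=C)O[Si](C)(C)C(C)(C)C | intermediate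
6 | (2R)-3-[(tert-butyldimethylsilyl)oxy]-2-[(4-methoxyphenyl)methoxy]but-3-enal | O=C[C@H](OCc1ccc(OC)cc1)C(=C)O[Si](C)(C)C(C)(C)C | intermediate
7 | tert-butyl 2-oxopropanoate | CC(=O)C(=O)OC(C)(C)C | starting material
8 | tert-butyl 2-[(trimethylsilyl)oxy]prop-2-enoate | C=C(O[Si](C)(C)C)C(=O)OC(C)(C)C | intermediate
9 | tert-butyl (4R,5S)-6-[(tert-butyldimethylsilyl)oxy]-5-[(4-methoxyphenyl)methoxy]-2-oxo-4-[(trimethylsilyl)oxy]hept-6-enoate (drawn as the O-silyl ether; may equally be the bromomagnesium alkoxide) | CC(C)(C)OC(=O)C(=O)C[C@@H](O[Si](C)(C)C)[C@H](OCc1ccc(OC)cc1)C(=C)O[Si](C)(C)C(C)(C)C | intermediate (not isolated)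
10 | tert-butyl (1R,4S,5R)-1-hydroxy-4-[(4-methoxyphenyl)methoxy]-3-oxo-5-[(trimethylsilyl)oxy]cyclohexane-1-carboxylate (drawn protonated at O1) | COc1ccc(CO[C@@H]2C(=O)C[C@@](O)(C(=O)OC(C)(C)C)C[C@H]2O[Si](C)(C)C)cc1 | intermediate (not isolated)
11 | tert-butyl (1R,4S,5R)-1,5-dihydroxy-4-[(4-methoxyphenyl)methoxy]-3-oxocyclohexane-1-carboxylate | COc1ccc(CO[C@@H]2C(=O)C[C@@](O)(C(=O)OC(C)(C)C)C[C@H]2O)cc1 | intermediate
12 | tert-butyl (1S,3R,4S,5R)-1,3,5-trihydroxy-4-[(4-methoxyphenyl)methoxy]cyclohexane-1-carboxylate | COc1ccc(CO[C@@H]2[C@H](O)C[C@@](O)(C(=O)OC(C)(C)C)C[C@H]2O)cc1 | intermediate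
13 | (2E)-3-(3,4-dihydroxyphenyl)prop-2-enoic acid | O=C(O)/C=C/c1ccc(O)c(O)c1 | starting material
14 | (2E)-3-{3,4-bis[(tert-butoxycarbonyl)oxy]phenyl}prop-2-enoic acid | O=C(O)/C=C/c1ccc(OC(=O)OC(C)(C)C)c(OC(=O)OC(C)(C)C)c1 | intermediate
15 | cyclic phenylboronate of 12 across O1 and O3 (5-OH free) | COc1ccc(CO[C@@H]2[C@H]3C[C@@](OB(c4ccccc4)O3)(C(=O)OC(C)(C)C)C[C@H]2O)cc1 | intermediate (not isolated)
16 | cyclic phenylboronate of 17 across O1 and O3 | COc1ccc(CO[C@@H]2[C@H]3C[C@@](OB(c4ccccc4)O3)(C(=O)OC(C)(C)C)C[C@H]2OC(=O)/C=C/c5ccc(OC(=O)OC(C)(C)C)c(OC(=O)OC(C)(C)C)c5)cc1 | intermediate (not isolated)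
17 | tert-butyl (1S,3R,4R,5R)-5-{[(2E)-3-{3,4-bis[(tert-butoxycarbonyl)oxy]phenyl}prop-2-enoyl]oxy}-1,3-dihydroxy-4-[(4-methoxyphenyl)methoxy]cyclohexane-1-carboxylate | COc1ccc(CO[C@@H]2[C@H](O)C[C@@](O)(C(=O)OC(C)(C)C)C[C@H]2OC(=O)/C=C/c3ccc(OC(=O)OC(C)(C)C)c(OC(=O)OC(C)(C)C)c3)cc1 | intermediate
18 | tert-butyl (1R,3R,4S,5R)-5-{[(2E)-3-{3,4-bis[(tert-butoxycarbonyl)oxy]phenyl}prop-2-enoyl]oxy}-1-hydroxy-4-[(4-methoxyphenyl)methoxy]-3-[(triethylsilyl)oxy]cyclohexane-1-carboxylate | COc1ccc(CO[C@@H]2[C@H](O[Si](CC)(CC)CC)C[C@@](O)(C(=O)OC(C)(C)C)C[C@H]2OC(=O)/C=C/c3ccc(OC(=O)OC(C)(C)C)c(OC(=O)OC(C)(C)C)c3)cc1 | intermediate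
19 | tert-butyl (1R,3R,4S,5R)-5-{[(2E)-3-{3,4-bis[(tert-butoxycarbonyl)oxy]phenyl}prop-2-enoyl]oxy}-1,4-dihydroxy-3-[(triethylsilyl)oxy]cyclohexane-1-carboxylate | O[C@@H]1[C@H](O[Si](CC)(CC)CC)C[C@@](O)(C(=O)OC(C)(C)C)C[C@H]1OC(=O)/C=C/c2ccc(OC(=O)OC(C)(C)C)c(OC(=O)OC(C)(C)C)c2 | intermediate
20 | tert-butyl (1R,3R,4S,5R)-5-{[(2E)-3-{3,4-bis[(tert-butoxycarbonyl)oxy]phenyl}prop-2-enoyl]oxy}-4-{[3-(tert-butoxy)-3-oxopropanoyl]oxy}-1-hydroxy-3-[(triethylsilyl)oxy]cyclohexane-1-carboxylate | CC(C)(C)OC(=O)CC(=O)O[C@@H]1[C@H](O[Si](CC)(CC)CC)C[C@@](O)(C(=O)OC(C)(C)C)C[C@H]1OC(=O)/C=C/c2ccc(OC(=O)OC(C)(C)C)c(OC(=O)OC(C)(C)C)c2 | intermediate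
21 | (1S,3R,4R,5R)-4-[(carboxyacetyl)oxy]-5-{[(2E)-3-(3,4-dihydroxyphenyl)prop-2-enoyl]oxy}-1,3-dihydroxycyclohexane-1-carboxylic acid | O=C(O)CC(=O)O[C@@H]1[C@H](O)C[C@@](O)(C(=O)O)C[C@H]1OC(=O)/C=C/c1ccc(O)c(O)c1 | target

**Step count.** Total: 14 steps. Longest linear sequence: 12 steps (steps 1–5, 7, 8, 10–14).

**Steps most likely to fail**

Step 7. The enol silane of a second molecule of 6 may outcompete the less nucleophilic 8 for the chelated aldehyde (oligomerisation). The magnesium aldolate may also close onto C1 from the wrong face or lactonise onto the ester. The fallback makes the two bonds in separate operations with no second enol silane present. It sets out from 2: opening with i-Bu2AlH should give (2R)-2-[(4-methoxyphenyl)methoxy]but-3-en-1-ol F1, and Dess–Martin oxidation the aldehyde (2R)-2-[(4-methoxyphenyl)methoxy]but-3-enal F2. The MgBr2·OEt2 chelation-controlled Mukaiyama aldol addition of 8 to F2 should give tert-butyl (4R,5R)-4-hydroxy-5-[(4-methoxyphenyl)methoxy]-2-oxohept-6-enoate F3. Wacker oxidation of its vinyl group (PdCl2, Cu(OAc)2, O2) should give the diketo ester tert-butyl (4R,5S)-4-hydroxy-5-[(4-methoxyphenyl)methoxy]-2,6-dioxoheptanoate F4. F4 is cyclised by an amine-catalysed intramolecular aldol reaction (pyrrolidine/AcOH, THF, rt) under equilibrating conditions, which favour the all-equatorial ring, and the route is rejoined at 11.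

Step 13. Acylation of the hindered 4-OH, flanked by the silyl ether and the caffeoyl ester, may be slow enough for DMAP-promoted migration of the caffeoyl group from O5 to O4 to compete. The fallback uses a base-free ring-opening acylation instead of a carbodiimide coupling. It sets out from 19: heating with Meldrum's acid (toluene, 80 °C) should give the malonic half ester tert-butyl (1R,3R,4S,5R)-5-{[(2E)-3-{3,4-bis[(tert-butoxycarbonyl)oxy]phenyl}prop-2-enoyl]oxy}-4-[(carboxyacetyl)oxy]-1-hydroxy-3-[(triethylsilyl)oxy]cyclohexane-1-carboxylate F5. F5 is deprotected under the conditions of step 14 and the route is rejoined at 21.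

Step 2. Coordination of palladium to the allylic acetal oxygen may steer the oxidation toward the aldehyde, or the acetal may be hydrolysed in the aqueous medium. The fallback builds the methyl ketone by carbonyl addition. It sets out from 2: oxidative cleavage of the alkene (OsO4 cat., NaIO4, 2,6-lutidine, dioxane/H2O) should give (4S)-2-(4-methoxyphenyl)-1,3-dioxolane-4-carbaldehyde F6. Addition of MeMgBr (THF, −78 °C) should give 1-[(4S)-2-(4-methoxyphenyl)-1,3-dioxolan-4-yl]ethan-1-ol F7 as a carbinol mixture. Dess–Martin oxidation of F7 rejoins the route at 3.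

**Further compounds**
F1 | step 7 | (2R)-2-[(4-methoxyphenyl)methoxy]but-3-en-1-ol | OC[C@H](OCc1ccc(OC)cc1)C=C
F2 | step 7 | (2R)-2-[(4-methoxyphenyl)methoxy]but-3-enal | O=C[C@H](OCc1ccc(OC)cc1)C=C
F3 | step 7 | tert-butyl (4R,5R)-4-hydroxy-5-[(4-methoxyphenyl)methoxy]-2-oxohept-6-enoate | CC(C)(C)OC(=O)C(=O)C[C@@H](O)[C@H](OCc1ccc(OC)cc1)C=C
F4 | step 7 | tert-butyl (4R,5S)-4-hydroxy-5-[(4-methoxyphenyl)methoxy]-2,6-dioxoheptanoate | CC(C)(C)OC(=O)C(=O)C[C@@H](O)[C@H](OCc1ccc(OC)cc1)C(C)=O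
F5 | step 13 | tert-butyl (1R,3R,4S,5R)-5-{[(2E)-3-{3,4-bis[(tert-butoxycarbonyl)oxy]phenyl}prop-2-enoyl]oxy}-4-[(carboxyacetyl)oxy]-1-hydroxy-3-[(triethylsilyl)oxy]cyclohexane-1-carboxylate | O=C(O)CC(=O)O[C@@H]1[C@H](O[Si](CC)(CC)CC)C[C@@](O)(C(=O)OC(C)(C)C)C[C@H]1OC(=O)/C=C/c2ccc(OC(=O)OC(C)(C)C)c(OC(=O)OC(C)(C)C)c2
F6 | step 2 | (4S)-2-(4-methoxyphenyl)-1,3-dioxolane-4-carbaldehyde | O=C[C@@H]1COC(c2ccc(OC)cc2)O1
F7 | step 2 | 1-[(4S)-2-(4-methoxyphenyl)-1,3-dioxolan-4-yl]ethan-1-ol | CC(O)[C@@H]1COC(c2ccc(OC)cc2)O1
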